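**Plan**

1. The target, 2,4-dihydroxy-5-methyl-6-(13-methyltetradecyl)benzoic acid (ring C1 = carboxyl-bearing carbon, C6 = chain-bearing carbon), is first taken back to its benzyl ester 4-O-ethyl ether 18. The benzene ring of 18 is then cut at C2–C3, C4–C5 and C1–C2.
2. This is possible because C3 is the only unsubstituted ring carbon and lies between the oxygenated C2 and C4. C3 and C4 come from ethoxyacetylene; C2, C5, C6 and C1 come from a vinylketene that already carries the methyl group, the chain and the ester and is released from diazo enone 12 (the C5–C6 bond arises in the Wolff shift).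
3. Diazo enone 12 is cut at the diazo group (diazo transfer to ethyl ketone 10), at the bond between the chain-bearing alkene carbon and the ketone carbon (Stille acylation with propanoyl chloride), at C–Sn (stannylcupration of alkynoate 7) and at the alkyne, which goes back to 14-methylpentadecanoic acid.
4. Forward, the chain is present from the start. The acid is homologated to the alk-2-ynoate (adding C1 and the carboxyl carbon), the propanoyl unit (C2, C5 and the C5 methyl) is joined next, and the only ring is formed in step 8 before a single deprotection.
5. The target has no stereocentre. The one stereochemical element of the route, the 2E geometry of 8, 10 and 12, comes from syn stannylcupration with protonation at low temperature and is kept through the coupling.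

Key step: step 8

Assumption: the side chain is the iso-branched 13-methyltetradecyl group written in the SMILES, so purchasable 14-methylpentadecanoic acid supplies it unchanged together with ring carbon C6.

**Route**

Step 1
Reactants: 1 14-methylpentadecanoic acid
Product: 2 14-methylpentadecan-1-ol
Conditions: LiAlH4, THF, 0 → 65 °C; then H2O, aq NaOH
Reagents that add atoms: none
Why: Lithium aluminium hydride reduction of a carboxylic acid to the primary alcohol is general, and the saturated branched chain offers no other reactive site.

Step 2
Reactants: 2 14-methylpentadecan-1-ol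
Product: 3 14-methylpentadecanal
Conditions: TEMPO (10 mol %), PhI(OAc)2 (1.1 equiv), CH2Cl2, 20 °C
Reagents that add atoms: none
Why: TEMPO-catalysed oxidation with PhI(OAc)2 as terminal oxidant should stop at the aldehyde for an unhindered primary alcohol.

Step 3
Reactants: 3 14-methylpentadecanal
Product: 4 1,1-dibromo-15-methylhexadec-1-ene
Conditions: CBr4 (2 equiv), PPh3 (4 equiv), CH2Cl2, 0 °C
Reagents that add atoms: carbon tetrabromide, BrC(Br)(Br)Br
Why: Dibromo-olefination (first stage of the Corey–Fuchs reaction), in which the ylide Ph3P=CBr2 formed from CBr4 and PPh3 undergoes a Wittig reaction with the aliphatic aldehyde and so adds the carbon that becomes ring C1.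

Step 4
Reactants: 4 1,1-dibromo-15-methylhexadec-1-ene; 5 benzyl chloroformate
Product: 7 benzyl 16-methylheptadec-2-ynoate, via lithium acetylide 6 (not isolated)
Conditions: n-BuLi (2.05 equiv), THF, −78 → 0 °C; then 5, −78 → 20 °C
Reagents that add atoms: none
Why: Second stage of the Corey–Fuchs reaction, in which bromine–lithium exchange, Fritsch–Buttenberg–Wiechell 1,2-shift and deprotonation give acetylide 6, which is C-acylated by the chloroformate at low temperature; the benzyl ester is chosen because it can be removed at the end without alkali.

Step 5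
Reactants: 7 benzyl 16-methylheptadec-2-ynoate
Product: 8 benzyl (2E)-16-methyl-3-(trimethylstannyl)heptadec-2-enoate
Conditions: Me3SnCu(SPh)Li (1.5 equiv; from Me3SnSnMe3, MeLi, then CuSPh), MeOH (1.7 equiv), THF, −100 → −78 °C; aq NH4Cl–NH3
Reagents that add atoms: lithium (phenylthio)(trimethylstannyl)cuprate, [Li+].C[Sn](C)(C)[Cu-]Sc1ccccc1
Why: Stannylcupration of an alk-2-ynoate, in which syn addition of Sn–Cu places tin on C3 and the methanol present protonates the alkenylcopper at −100 °C before it can equilibrate through the allenoate, so that tin ends trans to the ester (2E).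

Step 6
Reactants: 8 benzyl (2E)-16-methyl-3-(trimethylstannyl)heptadec-2-enoate; 9 propanoyl chloride
Product: 10 benzyl (2E)-3-(13-methyltetradecyl)-4-oxohex-2-enoate
Conditions: 9 (1.3 equiv), Pd2(dba)3 (2.5 mol %), P(2-furyl)3 (10 mol %), THF, 50 °C
Reagents that add atoms: none
Why: Stille acylation, in which the acid chloride adds oxidatively to zerovalent palladium, the alkenyl group passes from tin to palladium with retention and reductive elimination gives the enone with the 2E geometry intact; the trimethylstannyl group and the weakly bound furylphosphine are chosen to speed transfer from the alpha-branched alkenyl carbon.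

Step 7
Reactants: 10 benzyl (2E)-3-(13-methyltetradecyl)-4-oxohex-2-enoate
Product: 12 benzyl (2E)-5-diazo-3-(13-methyltetradecyl)-4-oxohex-2-enoate, via trifluoroacetyl diketone 11 (not isolated)
Conditions: LiN(SiMe3)2 (1.1 equiv), THF, −78 °C; CF3CO2CH2CF3 (1.2 equiv), −78 °C; aq HCl wash, crude carried on; 4-acetamidobenzenesulfonyl azide (1.5 equiv), Et3N (1.5 equiv), H2O (1 equiv), MeCN, 20 °C
Reagents that add atoms: 4-acetamidobenzenesulfonyl azide, CC(=O)Nc1ccc(cc1)S(=O)(=O)N=[N+]=[N-]; 2,2,2-trifluoroethyl trifluoroacetate, O=C(OCC(F)(F)F)C(F)(F)F (its trifluoroacetyl group is held only in 11)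
Why: Detrifluoroacetylative diazo transfer, in which the ketone can enolise only at the ethyl CH2 under kinetic deprotonation at −78 °C, the enolate undergoes Claisen condensation with the trifluoroethyl ester, and the sulfonyl azide transfers N2 to the activated methine with loss of the trifluoroacetyl group as the acyl sulfonamide; this is the standard entry to alpha,beta-unsaturated alpha'-diazo ketones, which cannot be made from an acid chloride and a diazoalkane.

Step 8
Reactants: 12 benzyl (2E)-5-diazo-3-(13-methyltetradecyl)-4-oxohex-2-enoate; 13 ethoxyacetylene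
Product: 18 benzyl 4-ethoxy-2-hydroxy-5-methyl-6-(13-methyltetradecyl)benzoate, via vinylketene 14 (not isolated), via cyclobutenone 15 (not isolated), via dienylketene 16 (not isolated), via cyclohexadienone 17 (not isolated)
Conditions: 13 (3 equiv), degassed ClCH2CH2Cl (0.3 M), hν (300 nm, Pyrex), 20 °C; then 80 °C, sealed, dark
Reagents that add atoms: none
Why: Light expels N2 from 12 and the alkenyl group shifts to the diazo carbon (photochemical Wolff rearrangement), which makes the C5–C6 bond and gives vinylketene 14. The nucleophilic unsubstituted carbon of 13 attacks the ketene carbonyl carbon (C2–C3) and the ethoxy-bearing carbon bonds to the ketene alpha carbon (C4–C5) in a [2+2] cycloaddition to cyclobutenone 15, whose conrotatory 4π opening (light or heat, reversible) gives dienylketene 16. Dienylketene 16 closes the six-membered ring by thermal disrotatory 6π electrocyclisation between the ketene carbon and the ester-bearing alkene carbon (C1–C2), and cyclohexadienone 17 tautomerises to the phenol, the closest known reaction type being the Danheiser benzannulation in its diazo ketone form with alkoxyacetylenes. No stereocentre is left, since the quaternary carbon of 15 and the sp3 carbon of 17 both end as aromatic carbons. The step needs one regiochemistry in the [2+2] event, which the polarity of the ynol ether fixes, so that the two oxygens come out meta with C3 unsubstituted between them. It also needs alkenyl migration to outrun hydrogen shift from the methyl group and the ester to stay clear of the ketene, for which direct irradiation of the diazo ketone and the 2E geometry (hydrogen, not the ester, on the inside of the closing triene) are relied on.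

Step 9
Reactants: 18 benzyl 4-ethoxy-2-hydroxy-5-methyl-6-(13-methyltetradecyl)benzoate
Product: 19 2,4-dihydroxy-5-methyl-6-(13-methyltetradecyl)benzoic acid
Conditions: BBr3 (5 equiv), CH2Cl2, −78 → 20 °C; then H2O, 0 °C
Reagents that add atoms: none
Why: Boron tribromide dealkylation, in which the Lewis acid activates the benzyl ester (chelated through the ortho borate) and the aryl ethyl ether for attack of bromide at the benzylic and ethyl carbons, so that one operation frees the acid and the 4-hydroxyl without the hot alkali that a 2,6-disubstituted 2,4-dihydroxybenzoate would answer by decarboxylation; the boron chelates are hydrolysed cold.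

**Compound list**

1 | 14-methylpentadecanoic acid | OC(=O)CCCCCCCCCCCCC(C)C | starting material
2 | 14-methylpentadecan-1-ol | OCCCCCCCCCCCCCC(C)C | intermediate
3 | 14-methylpentadecanal | O=CCCCCCCCCCCCCC(C)C | intermediate
4 | 1,1-dibromo-15-methylhexadec-1-ene | BrC(Br)=CCCCCCCCCCCCCC(C)C | intermediate
5 | benzyl chloroformate | O=C(Cl)OCc1ccccc1 | starting material
6 | (15-methylhexadec-1-yn-1-yl)lithium | [Li]C#CCCCCCCCCCCCCC(C)C | intermediate
7 | benzyl 16-methylheptadec-2-ynoate | O=C(OCc1ccccc1)C#CCCCCCCCCCCCCC(C)C | intermediate
8 | benzyl (2E)-16-methyl-3-(trimethylstannyl)heptadec-2-enoate (tin trans to the ester) | O=C(OCc1ccccc1)/C=C(/[Sn](C)(C)C)CCCCCCCCCCCCC(C)C | intermediate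
9 | propanoyl chloride | CCC(=O)Cl | starting material
10 | benzyl (2E)-3-(13-methyltetradecyl)-4-oxohex-2-enoate (ketone trans to the ester) | O=C(OCc1ccccc1)/C=C(/C(=O)CC)CCCCCCCCCCCCC(C)C | intermediate
11 | benzyl (2E)-7,7,7-trifluoro-5-methyl-3-(13-methyltetradecyl)-4,6-dioxohept-2-enoate (racemic, enolisable) | O=C(OCc1ccccc1)/C=C(/C(=O)C(C)C(=O)C(F)(F)F)CCCCCCCCCCCCC(C)C | intermediate
12 | benzyl (2E)-5-diazo-3-(13-methyltetradecyl)-4-oxohex-2-enoate | O=C(OCc1ccccc1)/C=C(/C(=O)C(C)=[N+]=[N-])CCCCCCCCCCCCC(C)C | intermediate
13 | ethoxyacetylene | CCOC#C | starting material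
14 | benzyl (2E)-4-methyl-3-(13-methyltetradecyl)-5-oxopenta-2,4-dienoate (vinylketene) | O=C=C(C)/C(CCCCCCCCCCCCC(C)C)=C/C(=O)OCc1ccccc1 | intermediate
15 | benzyl (2E)-3-(2-ethoxy-1-methyl-4-oxocyclobut-2-en-1-yl)-16-methylheptadec-2-enoate (racemic) | O=C1C=C(OCC)C1(C)/C(CCCCCCCCCCCCC(C)C)=C/C(=O)OCc1ccccc1 | intermediate
16 | benzyl (2E,4E)-5-ethoxy-4-methyl-3-(13-methyltetradecyl)-7-oxohepta-2,4,6-trienoate (dienylketene) | O=C=C/C(OCC)=C(C)\C(CCCCCCCCCCCCC(C)C)=C\C(=O)OCc1ccccc1 | intermediate
17 | benzyl 4-ethoxy-5-methyl-6-(13-methyltetradecyl)-2-oxocyclohexa-3,5-diene-1-carboxylate (racemic) | O=C1C=C(OCC)C(C)=C(CCCCCCCCCCCCC(C)C)C1C(=O)OCc1ccccc1 | intermediate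
18 | benzyl 4-ethoxy-2-hydroxy-5-methyl-6-(13-methyltetradecyl)benzoate | CCOc1cc(O)c(C(=O)OCc2ccccc2)c(CCCCCCCCCCCCC(C)C)c1C | intermediate
19 | 2,4-dihydroxy-5-methyl-6-(13-methyltetradecyl)benzoic acid | Cc1c(O)cc(O)c(C(=O)O)c1CCCCCCCCCCCCC(C)C | target

**Step count**

Total: 9 steps. Longest linear sequence: 9 steps (1 → 19).

**Steps most likely to fail**

Step 8. Three processes threaten it:
- hydrogen migration from the C-methyl group to the carbene centre in place of alkenyl migration;
- light-driven E-to-Z isomerisation of the ene-dicarbonyl unit, after which the ketene is captured by the ester carbonyl oxygen;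
- a slow [2+2] addition of the acceptor-substituted vinylketene, which leaves room for ketene dimerisation or acylation of the product phenol.

The fallback builds the ring by a Michael–Dieckmann annulation without any ketene. It sets out from aldehyde 3 and comes back to the route at target 19. Wittig reaction of 3 with 3-(triphenylphosphoranylidene)butan-2-one (toluene, 90 °C) should give (3E)-3,17-dimethyloctadec-3-en-2-one F1. Michael addition of dibenzyl malonate to F1 and Dieckmann closure in the same flask (NaH, THF, 65 °C) should give benzyl 3-methyl-2-(13-methyltetradecyl)-4,6-dioxocyclohexane-1-carboxylate F2 as a mixture of stereoisomers and enol forms. Bromination and dehydrobromination (Br2, DMF, 0 → 80 °C) aromatise it to benzyl 2,4-dihydroxy-5-methyl-6-(13-methyltetradecyl)benzoate F3. Hydrogenolysis (H2, Pd/C, EtOAc, 20 °C) then gives 19.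

Step 7. The amide base or the newly formed enolate may add in conjugate fashion to the doubly activated C2=C3 bond. Deprotonation at the allylic CH2 of the side chain (gamma to the ester) may also compete with deprotonation of the ethyl group.

The fallback replaces the lithium enolate by a neutral enol derivative. It sets out from ketone 10 and comes back to the route at diketone 11. Soft enolisation with Me3SiOTf and Et3N (CH2Cl2, 0 °C) should give benzyl (2E,4Z)-3-(13-methyltetradecyl)-4-[(trimethylsilyl)oxy]hexa-2,4-dienoate F4. C-Acylation of this silyl enol ether with trifluoroacetic anhydride (CH2Cl2, −20 → 0 °C) gives 11, which enters the diazo transfer of step 7 unchanged.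

Step 6. Transfer of the alpha-branched alkenyl group from tin to palladium may be slow, which leaves time for protodestannylation by adventitious HCl and for loss of the 2E geometry.

The fallback uses an alkenylchromium addition in place of the cross-coupling. It sets out from stannane 8 and comes back to the route at ketone 10. Iododestannylation with retention (I2, CH2Cl2, 0 °C) should give benzyl (2E)-3-iodo-16-methylheptadec-2-enoate F5. Nozaki–Hiyama–Kishi addition to propanal (CrCl2, NiCl2 cat., DMF, 20 °C) gives racemic benzyl (2E)-4-hydroxy-3-(13-methyltetradecyl)hex-2-enoate F6, which cannot lactonise because the ester is trans to the carbinol carbon. Dess–Martin oxidation (CH2Cl2, 20 °C) gives 10.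

Further compounds
F1 | step 8 | (3E)-3,17-dimethyloctadec-3-en-2-one | CC(=O)/C(C)=C/CCCCCCCCCCCCC(C)C
F2 | step 8 | benzyl 3-methyl-2-(13-methyltetradecyl)-4,6-dioxocyclohexane-1-carboxylate (mixture of stereoisomers) | O=C1CC(=O)C(C)C(CCCCCCCCCCCCC(C)C)C1C(=O)OCc1ccccc1
F3 | step 8 | benzyl 2,4-dihydroxy-5-methyl-6-(13-methyltetradecyl)benzoate | Cc1c(O)cc(O)c(C(=O)OCc2ccccc2)c1CCCCCCCCCCCCC(C)C
F4 | step 7 | benzyl (2E,4Z)-3-(13-methyltetradecyl)-4-[(trimethylsilyl)oxy]hexa-2,4-dienoate | O=C(OCc1ccccc1)/C=C(/C(O[Si](C)(C)C)=C/C)CCCCCCCCCCCCC(C)C
F5 | step 6 | benzyl (2E)-3-iodo-16-methylheptadec-2-enoate | O=C(OCc1ccccc1)/C=C(/I)CCCCCCCCCCCCC(C)C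
F6 | step 6 | benzyl (2E)-4-hydroxy-3-(13-methyltetradecyl)hex-2-enoate (racemic) | O=C(OCc1ccccc1)/C=C(/C(O)CC)CCCCCCCCCCCCC(C)C
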